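**Retrosynthetic overview**
- The target is opened at the C6 ester: (S)-2-methylglycidate is put on last.
- The ten-membered ring is closed at C6–C7 by an intramolecular Barbier-type allylation of a 3-(acetoxymethyl)butenolide onto the (Z)-enal. This sets C6 and C7 and forms the α-methylene lactone.
- The butenolide (C8–O, C7=C11) comes from a Ni/Cr coupling–lactonisation of the C8 aldehyde with a (Z)-β-iodoacrylate.
- The 3(2H)-furanone and the C10 quaternary centre come from an Au-catalysed heterocyclisation/1,2-methyl shift of an (R)-α-ketol (key step; chirality relayed from the carbinol to C10).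
- The α-ketol comes from butane-2,3-dione and (Z)-3-methylpent-2-en-4-yn-1-ol (new asymmetric alkynylation), with C8 from trimethyl orthoformate. Ring order: furanone, then butenolide, then carbocycle.

Assumption: C-labels follow germacrane numbering (C1 ketone, C3–O–C10 bridge, C12 lactone carbonyl on O–C8); the enynol and the glycidate ester are bought as the single stereoisomers named; the ligand enantiomers in steps 2 and 6 are those that give the configurations drawn.

**Route**

Step 1
Reactants: 1 (2Z)-3-methylpent-2-en-4-yn-1-ol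
Product: 2 tert-butyldimethyl{[(2Z)-3-methylpent-2-en-4-yn-1-yl]oxy}silane
Conditions: TBSCl, imidazole, CH2Cl2, 0 °C → rt
Reagents that add atoms: tert-butyldimethylsilyl chloride, CC(C)(C)[Si](C)(C)Cl
Why: Standard silylation; the free (Z)-allylic OH must be masked because (Z)-2-en-4-yn-1-ols cycloisomerise to furans under the π-acid used in step 4.

Step 2
Reactants: 2 tert-butyldimethyl{[(2Z)-3-methylpent-2-en-4-yn-1-yl]oxy}silane; 3 butane-2,3-dione
Product: 4 (3R,6Z)-8-[(tert-butyldimethylsilyl)oxy]-3-hydroxy-3,6-dimethyloct-6-en-4-yn-2-one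
Conditions: [Rh(OAc)2(H2O)(iPr-Phebox)] (5 mol %), 3 (2 equiv), Et2O, 25 °C
Reagents that add atoms: none
Why: Proposed new method: enantioselective mono-alkynylation of a symmetrical dialkyl 1,2-diketone by a chiral Rh(III)–Phebox carboxylate; acetate-assisted C–H metalation of the terminal enyne gives a Rh–alkynyl, the s-cis dione binds through both carbonyl oxygens as an α-keto ester does, 1,2-insertion of the activated C=O into Rh–C sets the tertiary carbinol (3R, ligand-controlled face) and protonolysis by the next alkyne turns the cycle over; the two carbonyls are homotopic so no regiochemistry arises, the adduct is no longer a chelating 1,2-dicarbonyl and should not react twice, and base-free conditions avoid aldol self-condensation of the dione; closest known reaction type: Rh(III)–Phebox (or Zn/amino alcohol) catalysed asymmetric alkynylation of α-keto esters.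

Step 3
Reactants: 4 (3R,6Z)-8-[(tert-butyldimethylsilyl)oxy]-3-hydroxy-3,6-dimethyloct-6-en-4-yn-2-one; 5 trimethyl orthoformate
Product: 8 (4R,7Z)-9-[(tert-butyldimethylsilyl)oxy]-4-hydroxy-1,1-dimethoxy-4,7-dimethylnon-7-en-5-yn-3-one, via bis-TMS enol ether 6 (not isolated), via O-TMS keto acetal 7 (not isolated)
Conditions: TMSOTf (2.3 equiv), Et3N, CH2Cl2, 0 °C; pentane filtration; 5, TMSOTf (5 mol %), CH2Cl2, −78 °C; then citric acid, MeOH, rt
Reagents that add atoms: none
Why: Mukaiyama-type addition of the only possible silyl enol ether (CH3 side) to the dimethoxycarbenium ion from the orthoformate installs C8 at the aldehyde oxidation level without touching the carbinol centre; mild acidic methanolysis then removes only the tertiary O-TMS group (acetal exchange with MeOH is degenerate, TBS stays).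

Step 4
Reactants: 8 (4R,7Z)-9-[(tert-butyldimethylsilyl)oxy]-4-hydroxy-1,1-dimethoxy-4,7-dimethylnon-7-en-5-yn-3-one
Product: 10 2-{(2R)-5-[(2Z)-4-hydroxybut-2-en-2-yl]-2-methyl-3-oxo-2,3-dihydrofuran-2-yl}acetaldehyde, via furanone acetal 9 (not isolated)
Conditions: (JohnPhos)Au(MeCN)SbF6 (5 mol %), CH2Cl2, rt; then 1 M HCl, THF, rt
Reagents that add atoms: water, O
Why: Heterocyclisation/1,2-alkyl migration domino (α-ketol-type shift) of a 2-hydroxy-2-alkynyl ketone: the ketone oxygen attacks the Au-activated alkyne 5-endo, the methyl group then migrates suprafacially from the carbinol carbon to the adjacent oxocarbenium carbon, so the (R)-carbinol is relayed to the (R)-quaternary C10 while the carbinol carbon becomes the furanone C=O; protodeauration follows, and aqueous acid then cleaves the acetal and the TBS ether (soft cationic Au(I) is chosen to spare the acetal).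

Step 5
Reactants: 11 methyl propiolate; 12 formaldehyde (from paraformaldehyde)
Product: 14 methyl (2Z)-2-(acetoxymethyl)-3-iodoprop-2-enoate, via iodo alcohol 13 (not isolated)
Conditions: MgI2, CH2O, CH2Cl2, −20 → 0 °C; then Ac2O, DMAP (cat.), 0 °C
Reagents that add atoms: magnesium iodide, [Mg+2].[I-].[I-]; acetic anhydride, CC(=O)OC(C)=O
Why: β-Iodo Morita–Baylis–Hillman (iodo-aldol) reaction: iodide adds to the propiolate and the iodo-allenolate is hydroxymethylated at C-α with kinetic (Z) geometry (I cis to CO2Me); acetylation of the magnesium alkoxide gives the bifunctional linchpin.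

Step 6
Reactants: 10 2-{(2R)-5-[(2Z)-4-hydroxybut-2-en-2-yl]-2-methyl-3-oxo-2,3-dihydrofuran-2-yl}acetaldehyde; 14 methyl (2Z)-2-(acetoxymethyl)-3-iodoprop-2-enoate
Product: 16 [(5S)-5-({(2R)-5-[(2Z)-4-hydroxybut-2-en-2-yl]-2-methyl-3-oxo-2,3-dihydrofuran-2-yl}methyl)-2-oxo-2,5-dihydrofuran-3-yl]methyl acetate, via open hydroxy ester 15 (not isolated)
Conditions: CrCl2 (4 equiv), NiCl2 (2 mol %), chiral oxazoline–sulfonamide ligand, Et3N, THF, rt; then PPTS, CH2Cl2
Reagents that add atoms: none
Why: Asymmetric Nozaki–Hiyama–Kishi coupling: the alkenyl–Cr species adds only to the aldehyde (ketone, allylic acetate and free OH tolerated) with retention of (Z) geometry, so the C8 alkoxide lactonises onto the cis ester; C8 (S) is set by the chiral Cr ligand (reagent control), since the β-quaternary centre gives no reliable 1,3-induction.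

Step 7
Reactants: 16 [(5S)-5-({(2R)-5-[(2Z)-4-hydroxybut-2-en-2-yl]-2-methyl-3-oxo-2,3-dihydrofuran-2-yl}methyl)-2-oxo-2,5-dihydrofuran-3-yl]methyl acetate
Product: 17 [(5S)-5-({(2R)-2-methyl-3-oxo-5-[(2Z)-4-oxobut-2-en-2-yl]-2,3-dihydrofuran-2-yl}methyl)-2-oxo-2,5-dihydrofuran-3-yl]methyl acetate
Conditions: MnO2, CH2Cl2, rt, dark
Reagents that add atoms: none
Why: Chemoselective MnO2 oxidation of the only allylic alcohol; neutral conditions preserve the (Z)-enal and the base-sensitive butenolide acetate.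

Step 8
Reactants: 17 [(5S)-5-({(2R)-2-methyl-3-oxo-5-[(2Z)-4-oxobut-2-en-2-yl]-2,3-dihydrofuran-2-yl}methyl)-2-oxo-2,5-dihydrofuran-3-yl]methyl acetate
Product: 18 (6R,7S,8S,10R)-6-hydroxy-1-oxo-3,10-epoxygermacra-2,4(Z),11(13)-trien-12,8-olide
Conditions: Pd(PPh3)4 (10 mol %), InI (2 equiv), THF (2 mM), rt; aq NH4Cl
Reagents that add atoms: none
Why: Pd/In umpolung Barbier-type allylation: Pd(0) ionises the allylic acetate, InI reduces the π-allyl to an allylindium(III) with the metal on the exocyclic CH2, and this adds 1,2 through C7 to the tethered enal in a chair Zimmerman–Traxler transition state; attack anti to the C8 side chain gives the 7,8-trans lactone, the ring-locked E-type allyl geometry with the aldehyde substituent equatorial gives the 6,7-anti carbinol (6R), and the exocyclic methylene is regenerated.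

Step 9
Reactants: 19 methyl (2S)-2-methyloxirane-2-carboxylate
Product: 20 potassium (2S)-2-methyloxirane-2-carboxylate
Conditions: KOH (1.0 equiv), MeOH, 0 °C; evaporate
Reagents that add atoms: potassium hydroxide, [K+].[OH-]
Why: Ester saponification (BAc2) at low temperature leaves the epoxide and its quaternary stereocentre untouched; the salt is used because the free glycidic acid is labile.

Step 10
Reactants: 18 (6R,7S,8S,10R)-6-hydroxy-1-oxo-3,10-epoxygermacra-2,4(Z),11(13)-trien-12,8-olide; 20 potassium (2S)-2-methyloxirane-2-carboxylate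
Product: 22 (6R,7R,8S,10R)-1-oxo-3,10-epoxygermacra-2,4(Z),11(13)-trien-12,8-olid-6-yl (2S)-2-methyloxirane-2-carboxylate (CNP0321429.1), via mixed anhydride 21 (not isolated)
Conditions: 2,4,6-trichlorobenzoyl chloride, THF, 0 °C; then 18, Et3N, DMAP, toluene, 0 °C → rt
Reagents that add atoms: none
Why: Yamaguchi esterification: the mixed anhydride is attacked by DMAP at the less hindered glycidoyl carbonyl and the acyl-pyridinium acylates the C6 alcohol faster than translactonisation; no stereocentre is touched (the C7 descriptor changes from S to R only through CIP priorities).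

**Compound list**

1 | (2Z)-3-methylpent-2-en-4-yn-1-ol | C#C/C(C)=C\CO | starting material
2 | tert-butyldimethyl{[(2Z)-3-methylpent-2-en-4-yn-1-yl]oxy}silane | C#C/C(C)=C\CO[Si](C)(C)C(C)(C)C | intermediate
3 | butane-2,3-dione | CC(=O)C(C)=O | starting material
4 | (3R,6Z)-8-[(tert-butyldimethylsilyl)oxy]-3-hydroxy-3,6-dimethyloct-6-en-4-yn-2-one | CC(=O)[C@](C)(O)C#C/C(C)=C\CO[Si](C)(C)C(C)(C)C | intermediate
5 | trimethyl orthoformate | COC(OC)OC | starting material
6 | (3R,6Z)-8-[(tert-butyldimethylsilyl)oxy]-3,6-dimethyl-2,3-bis[(trimethylsilyl)oxy]octa-1,6-dien-4-yne | C=C(O[Si](C)(C)C)[C@](C)(O[Si](C)(C)C)C#C/C(C)=C\CO[Si](C)(C)C(C)(C)C | intermediate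
7 | (4R,7Z)-9-[(tert-butyldimethylsilyl)oxy]-1,1-dimethoxy-4,7-dimethyl-4-[(trimethylsilyl)oxy]non-7-en-5-yn-3-one | COC(OC)CC(=O)[C@](C)(O[Si](C)(C)C)C#C/C(C)=C\CO[Si](C)(C)C(C)(C)C | intermediate
8 | (4R,7Z)-9-[(tert-butyldimethylsilyl)oxy]-4-hydroxy-1,1-dimethoxy-4,7-dimethylnon-7-en-5-yn-3-one | COC(OC)CC(=O)[C@](C)(O)C#C/C(C)=C\CO[Si](C)(C)C(C)(C)C | intermediate
9 | (2R)-5-{(2Z)-4-[(tert-butyldimethylsilyl)oxy]but-2-en-2-yl}-2-(2,2-dimethoxyethyl)-2-methylfuran-3(2H)-one | COC(OC)C[C@@]1(C)OC(=CC1=O)/C(C)=C\CO[Si](C)(C)C(C)(C)C | intermediate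
10 | 2-{(2R)-5-[(2Z)-4-hydroxybut-2-en-2-yl]-2-methyl-3-oxo-2,3-dihydrofuran-2-yl}acetaldehyde | O=CC[C@@]1(C)OC(=CC1=O)/C(C)=C\CO | intermediate
11 | methyl propiolate | C#CC(=O)OC | starting material
12 | formaldehyde (used as paraformaldehyde) | C=O | starting material
13 | methyl (2Z)-2-(hydroxymethyl)-3-iodoprop-2-enoate | COC(=O)/C(=C\I)CO | intermediate
14 | methyl (2Z)-2-(acetoxymethyl)-3-iodoprop-2-enoate | COC(=O)/C(=C\I)COC(C)=O | intermediate
15 | methyl (2Z,4S)-2-(acetoxymethyl)-4-hydroxy-5-{(2R)-5-[(2Z)-4-hydroxybut-2-en-2-yl]-2-methyl-3-oxo-2,3-dihydrofuran-2-yl}pent-2-enoate | COC(=O)/C(COC(C)=O)=C\[C@@H](O)C[C@@]1(C)OC(=CC1=O)/C(C)=C\CO | intermediate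
16 | [(5S)-5-({(2R)-5-[(2Z)-4-hydroxybut-2-en-2-yl]-2-methyl-3-oxo-2,3-dihydrofuran-2-yl}methyl)-2-oxo-2,5-dihydrofuran-3-yl]methyl acetate | CC(=O)OCC1=C[C@H](C[C@@]2(C)OC(=CC2=O)/C(C)=C\CO)OC1=O | intermediate
17 | [(5S)-5-({(2R)-2-methyl-3-oxo-5-[(2Z)-4-oxobut-2-en-2-yl]-2,3-dihydrofuran-2-yl}methyl)-2-oxo-2,5-dihydrofuran-3-yl]methyl acetate | CC(=O)OCC1=C[C@H](C[C@@]2(C)OC(=CC2=O)/C(C)=C\C=O)OC1=O | intermediate
18 | (6R,7S,8S,10R)-6-hydroxy-1-oxo-3,10-epoxygermacra-2,4(Z),11(13)-trien-12,8-olide | C=C1C(=O)O[C@H]2C[C@@]3(C)OC(=CC3=O)/C(C)=C\[C@@H](O)[C@H]12 | intermediate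
19 | methyl (2S)-2-methyloxirane-2-carboxylate | COC(=O)[C@]1(C)CO1 | starting material
20 | potassium (2S)-2-methyloxirane-2-carboxylate | [K+].[O-]C(=O)[C@]1(C)CO1 | intermediate
21 | (2S)-2-methyloxirane-2-carboxylic 2,4,6-trichlorobenzoic anhydride | O=C(OC(=O)[C@]1(C)CO1)c1c(Cl)cc(Cl)cc1Cl | intermediate
22 | (6R,7R,8S,10R)-1-oxo-3,10-epoxygermacra-2,4(Z),11(13)-trien-12,8-olid-6-yl (2S)-2-methyloxirane-2-carboxylate | C=C1C(=O)O[C@H]2C[C@@]3(C)OC(=CC3=O)/C(C)=C\[C@@H](OC(=O)[C@]3(C)CO3)[C@H]12 | target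

**Step count and risks**

Total step count: 10. Longest linear sequence: 8 (steps 1, 2, 3, 4, 6, 7, 8, 10).

Steps most likely to fail:

Step 2 (the proposed new alkynylation). The dione may react sluggishly, bind poorly, or give low ee. The fallback sets out from 2 and uses the established α-keto ester version of the reaction. Alkyne 2 is added to methyl pyruvate (CC(=O)C(=O)OC) under Rh–Phebox or Zn(OTf)2/amino alcohol catalysis to give methyl (2R,5Z)-7-[(tert-butyldimethylsilyl)oxy]-2-hydroxy-2,5-dimethylhept-5-en-3-ynoate F1. MeNH(OMe)·HCl/iPrMgCl converts this into the Weinreb amide (2R,5Z)-7-[(tert-butyldimethylsilyl)oxy]-2-hydroxy-N-methoxy-N,2,5-trimethylhept-5-en-3-ynamide F2. Excess MeMgBr at −20 °C then gives the methyl ketone, and the route is rejoined at 4 (two extra steps).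

Step 4 (the heterocyclisation/1,2-shift). The cationic gold may ionise the β-keto acetal or be diverted by the enyne. The fallback sets out from silyl ether 7, isolated instead of being methanolysed, and uses the electrophile-induced form of the same domino. NIS in CH2Cl2 triggers iodonium-induced cyclisation and 1,2-methyl shift with loss of the silyl group, giving (2R)-5-{(2Z)-4-[(tert-butyldimethylsilyl)oxy]but-2-en-2-yl}-2-(2,2-dimethoxyethyl)-4-iodo-2-methylfuran-3(2H)-one F3. Reductive deiodination (Pd(PPh3)4 cat., Bu3SnH, THF) returns the route at 9, which is hydrolysed to 10 as before.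

Step 8 (the macrocyclisation). The one-pot Pd/In allylation may give oligomers, protonated allyl, or the wrong ring diastereomer. The fallback sets out from 17 and separates metalation from ring closure. Pd(0)/Me3SnSnMe3 converts the allylic acetate into the isolable allylstannane (5S)-5-({(2R)-2-methyl-3-oxo-5-[(2Z)-4-oxobut-2-en-2-yl]-2,3-dihydrofuran-2-yl}methyl)-3-[(trimethylstannyl)methyl]furan-2(5H)-one F4. InCl3 (EtOAc, −78 °C → rt, high dilution) then transmetalates it to the allylindium dichloride, which cyclises through the same closed transition state, and the route is rejoined at 18.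

Further compounds
F1 | step 2 | methyl (2R,5Z)-7-[(tert-butyldimethylsilyl)oxy]-2-hydroxy-2,5-dimethylhept-5-en-3-ynoate | COC(=O)[C@](C)(O)C#C/C(C)=C\CO[Si](C)(C)C(C)(C)C
F2 | step 2 | (2R,5Z)-7-[(tert-butyldimethylsilyl)oxy]-2-hydroxy-N-methoxy-N,2,5-trimethylhept-5-en-3-ynamide | CON(C)C(=O)[C@](C)(O)C#C/C(C)=C\CO[Si](C)(C)C(C)(C)C
F3 | step 4 | (2R)-5-{(2Z)-4-[(tert-butyldimethylsilyl)oxy]but-2-en-2-yl}-2-(2,2-dimethoxyethyl)-4-iodo-2-methylfuran-3(2H)-one | COC(OC)C[C@@]1(C)OC(/C(C)=C\CO[Si](C)(C)C(C)(C)C)=C(I)C1=O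
F4 | step 8 | (5S)-5-({(2R)-2-methyl-3-oxo-5-[(2Z)-4-oxobut-2-en-2-yl]-2,3-dihydrofuran-2-yl}methyl)-3-[(trimethylstannyl)methyl]furan-2(5H)-one | C[Sn](C)(C)CC1=C[C@H](C[C@@]2(C)OC(=CC2=O)/C(C)=C\C=O)OC1=O
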